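The plan disconnects the C1–C2 bond of ring B and ties the C1 oxygen back onto C4. The feature used is that the carbinol carbon C1 and the aryl-bearing carbon C4 are both attached directly to ring A and face each other across ring B, so a single oxygen can link them in a five-membered ether. Metalation of that ether at C1 should set off a [2,3]-Wittig ring expansion which, in one operation, closes ring B through the C1–C2 bond, releases the C1 hydroxyl, leaves a C3=C4 alkene and hands the configuration of the quaternary ether carbon on to C1. The precursor is an (S)-1-naphthyl-1-vinylphthalan with a protected naphthol; hydroxyl-directed hydrogenation later sets C4.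

Key step: step 7

Remarks
- Numbering: C1–C4 and the ring letters refer to the tetralin core of the target. Ring A is the methoxy-bearing benzo ring and ring B the partly saturated ring.
- Protecting group: the naphthol is carried as its 2-(trimethylsilyl)ethoxymethyl (SEM) ether. The acetal directs the ortho-lithiation used to join the fragments, leaves no free ortho or peri position on its ring, and is removed by fluoride, so no acid is needed once the benzylic C1 carbinol exists.
- Handling: the tertiary diaryl(vinyl) carbinol and its cyclic ether ionise easily, so compounds 10 to 13 are kept basic (amine-deactivated silica).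
- Assumption: the absolute configuration of resolved 11 is assigned by X-ray crystallography (anomalous dispersion) before it is carried on.

Step 1
Reactants: 1 naphthalene-1,8-diol
Product: 2 8-methoxynaphthalen-1-ol
Conditions: MeI (1.05 equiv), K2CO3, acetone, reflux
Reagents that add atoms: iodomethane, CI
Why: Williamson ether synthesis; after the first methylation the remaining hydroxyl is held in a peri hydrogen bond to the new methoxy oxygen and is much less acidic, so alkylation should stop at the monoether.

Step 2
Reactants: 2 8-methoxynaphthalen-1-ol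
Product: 3 1-methoxy-8-{[2-(trimethylsilyl)ethoxy]methoxy}naphthalene
Conditions: NaH, DMF, 0 °C; SEMCl, 0 °C → rt
Reagents that add atoms: 2-(trimethylsilyl)ethoxymethyl chloride, C[Si](C)(C)CCOCCl
Why: Williamson-type O-alkylation of the sodium naphtholate with a reactive chloromethyl ether installs the acetal that later directs ortho-lithiation and is cleaved by fluoride.

Step 3
Reactants: 4 (3-methoxyphenyl)methanol
Product: 7 7-methoxy-2-benzofuran-1(3H)-one (7-methoxyphthalide), via dilithio species 5 (not isolated), via hydroxy acid 6 (not isolated)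
Conditions: n-BuLi (2.2 equiv), TMEDA, toluene, 0 °C → rt; CO2, −78 °C → rt; 2 M HCl
Reagents that add atoms: carbon dioxide, O=C=O
Why: directed ortho-metalation in which the lithium alkoxide and the methoxy group cooperate to place lithium on the carbon between them, followed by carboxylation and acid-promoted lactonisation.

Step 4
Reactants: 3 1-methoxy-8-{[2-(trimethylsilyl)ethoxy]methoxy}naphthalene; 7 7-methoxy-2-benzofuran-1(3H)-one
Product: 10 rac-1-[2-(hydroxymethyl)-6-methoxyphenyl]-1-(8-methoxy-1-{[2-(trimethylsilyl)ethoxy]methoxy}naphthalen-2-yl)prop-2-en-1-ol, via aryllithium 8 (not isolated), via keto alkoxide 9 (not isolated)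
Conditions: 3, n-BuLi, TMEDA, Et2O, 0 °C; 7, THF, −78 → −20 °C; CH2=CHMgBr (3 equiv), −20 °C → rt; H2O
Reagents that add atoms: vinylmagnesium bromide, C=C[Mg]Br
Why: acetal-directed ortho-lithiation at C2 of the naphthalene (the peri position is blocked), nucleophilic acyl substitution on the lactone that should stop at the crowded keto alkoxide, and Grignard 1,2-addition to the non-enolisable diaryl ketone; the carbinol centre forms as a racemate.

Step 5
Reactants: 10 rac-1-[2-(hydroxymethyl)-6-methoxyphenyl]-1-(8-methoxy-1-{[2-(trimethylsilyl)ethoxy]methoxy}naphthalen-2-yl)prop-2-en-1-ol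
Product: 11 (1S)-1-[2-(hydroxymethyl)-6-methoxyphenyl]-1-(8-methoxy-1-{[2-(trimethylsilyl)ethoxy]methoxy}naphthalen-2-yl)prop-2-en-1-ol
Conditions: preparative HPLC, amylose tris(3,5-dimethylphenylcarbamate) on silica, heptane/i-PrOH, 0.1% Et2NH
Reagents that add atoms: none
Why: resolution of a racemate by chromatography on a chiral stationary phase, a standard method for tertiary 2-(hydroxymethyl)aryl carbinols, supplies the only stereocentre of the precursor in the (S) form, and the amine additive keeps the ionisable tertiary carbinol from racemising.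

Step 6
Reactants: 11 (1S)-1-[2-(hydroxymethyl)-6-methoxyphenyl]-1-(8-methoxy-1-{[2-(trimethylsilyl)ethoxy]methoxy}naphthalen-2-yl)prop-2-en-1-ol
Product: 13 (1S)-7-methoxy-1-(8-methoxy-1-{[2-(trimethylsilyl)ethoxy]methoxy}naphthalen-2-yl)-1-vinyl-1,3-dihydro-2-benzofuran, via primary tosylate 12 (not isolated)
Conditions: NaH (2.5 equiv), THF, 0 °C; TsCl (1.05 equiv), 0 °C → rt
Reagents that add atoms: none
Why: intramolecular Williamson etherification (5-exo-tet): the unhindered primary benzylic alkoxide is sulfonylated first and the tertiary alkoxide then displaces the tosylate, so no bond to the stereocentre is broken and the configuration is retained, while the basic medium prevents ionisation of the tertiary C–O bond.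

Step 7
Reactants: 13 (1S)-7-methoxy-1-(8-methoxy-1-{[2-(trimethylsilyl)ethoxy]methoxy}naphthalen-2-yl)-1-vinyl-1,3-dihydro-2-benzofuran
Product: 15 (1S)-5-methoxy-4-(8-methoxy-1-{[2-(trimethylsilyl)ethoxy]methoxy}naphthalen-2-yl)-1,2-dihydronaphthalen-1-ol, via C1-lithiated phthalan 14 (not isolated)
Conditions: t-BuLi (1.3 equiv), THF, −78 °C, then −78 → −40 °C; H2O
Reagents that add atoms: none
Why: Proposed new method: t-BuLi should remove a proton from the C1 methylene, which is benzylic to ring A and next to the ring oxygen that pre-coordinates lithium, and the α-oxy carbanion 14 then bonds to the vinyl terminus C2 through a five-membered, six-electron [2,3]-sigmatropic transition state (C1, O, C4, C3, C2) while the O–C4 bond breaks, leaving the C1 lithium alkoxide and a C3=C4 alkene conjugated to both arenes. The closest known reactions are the [2,3]-Wittig rearrangement of benzyl allyl ethers and the [2,3] ring expansions of 2-vinyl cyclic ethers and onium ylides; a carbanion placed inside the ether ring, across the oxygen from the vinyl-bearing carbon, has not been shown to rearrange in this way. Ring B closes by this suprafacial sigmatropic ring expansion of the five-membered ether into a six-membered carbocycle, through a bridged, oxanorbornene-like transition state, not by a polar cyclisation of an open chain. The new C1 stereocentre is controlled by the quaternary ether carbon C4, because the tethered vinyl group can reach C1 only on the face on which it sits, so (S)-13 should give (1S)-15 while the C4 centre itself is consumed. The step needs metalation at C1 only and [2,3] over [1,2] migration: C4 bears no hydrogen, the positions ortho and peri to the acetal oxygen are all substituted, a hindered base at −78 °C should disfavour ring lithiation beside the methoxy groups and SN2′ attack on the vinyl group, and the [1,2] path would have to form a strained benzocyclobutenol. The driving force is the conversion of a carbanion into an alkoxide together with the formation of the conjugated diaryl alkene.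

Step 8
Reactants: 15 (1S)-5-methoxy-4-(8-methoxy-1-{[2-(trimethylsilyl)ethoxy]methoxy}naphthalen-2-yl)-1,2-dihydronaphthalen-1-ol
Product: 16 (1S,4R)-5-methoxy-4-(8-methoxy-1-{[2-(trimethylsilyl)ethoxy]methoxy}naphthalen-2-yl)-1,2,3,4-tetrahydronaphthalen-1-ol
Conditions: [Ir(cod)(PCy3)(py)]PF6 (5 mol %), H2 (1 atm), CH2Cl2, 0 °C → rt
Reagents that add atoms: none
Why: hydroxyl-directed homogeneous hydrogenation: the C1 hydroxyl binds the cationic iridium centre and hydrogen is delivered to the face of C3=C4 on which it sits, so the new C4–H is cis to the hydroxyl, the naphthyl group ends up trans and C4 should be (R).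

Step 9
Reactants: 16 (1S,4R)-5-methoxy-4-(8-methoxy-1-{[2-(trimethylsilyl)ethoxy]methoxy}naphthalen-2-yl)-1,2,3,4-tetrahydronaphthalen-1-ol
Product: 17 (1S,4R)-4-(1-hydroxy-8-methoxynaphthalen-2-yl)-5-methoxy-1,2,3,4-tetrahydronaphthalen-1-ol
Conditions: Bu4NF (5 equiv), THF/DMPU, 60 °C, argon; aq NH4Cl
Reagents that add atoms: none
Why: fluoride-induced fragmentation of the 2-(trimethylsilyl)ethoxymethyl ether (attack at silicon, loss of ethene and formaldehyde) frees the naphthol under basic conditions that cannot ionise the benzylic C1 carbinol or epimerise C4.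

Compound list
1 | naphthalene-1,8-diol | Oc1cccc2cccc(O)c12 | starting material
2 | 8-methoxynaphthalen-1-ol | COc1cccc2cccc(O)c12 | intermediate
3 | 1-methoxy-8-{[2-(trimethylsilyl)ethoxy]methoxy}naphthalene | COc1cccc2cccc(OCOCC[Si](C)(C)C)c12 | intermediate
4 | (3-methoxyphenyl)methanol | COc1cccc(CO)c1 | starting material
5 | lithium (2-lithio-3-methoxyphenyl)methanolate (formed in the flask, not isolated) | COc1cccc(CO[Li])c1[Li] | intermediate
6 | 2-(hydroxymethyl)-6-methoxybenzoic acid (formed in the flask, not isolated) | COc1cccc(CO)c1C(=O)O | intermediate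
7 | 7-methoxy-2-benzofuran-1(3H)-one (7-methoxyphthalide) | COc1cccc2c1C(=O)OC2 | intermediate
8 | (8-methoxy-1-{[2-(trimethylsilyl)ethoxy]methoxy}naphthalen-2-yl)lithium (formed in the flask, not isolated) | [Li]c1ccc2cccc(OC)c2c1OCOCC[Si](C)(C)C | intermediate
9 | lithium [3-methoxy-2-(8-methoxy-1-{[2-(trimethylsilyl)ethoxy]methoxy}naphthalene-2-carbonyl)phenyl]methanolate, open form of the lactol alkoxide (formed in the flask, not isolated) | COc1cccc(CO[Li])c1C(=O)c1ccc2cccc(OC)c2c1OCOCC[Si](C)(C)C | intermediate
10 | rac-1-[2-(hydroxymethyl)-6-methoxyphenyl]-1-(8-methoxy-1-{[2-(trimethylsilyl)ethoxy]methoxy}naphthalen-2-yl)prop-2-en-1-ol | COc1cccc(CO)c1C(O)(C=C)c1ccc2cccc(OC)c2c1OCOCC[Si](C)(C)C | intermediate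
11 | (1S)-1-[2-(hydroxymethyl)-6-methoxyphenyl]-1-(8-methoxy-1-{[2-(trimethylsilyl)ethoxy]methoxy}naphthalen-2-yl)prop-2-en-1-ol | COc1cccc(CO)c1[C@](O)(C=C)c1ccc2cccc(OC)c2c1OCOCC[Si](C)(C)C | intermediate
12 | {2-[(1S)-1-hydroxy-1-(8-methoxy-1-{[2-(trimethylsilyl)ethoxy]methoxy}naphthalen-2-yl)prop-2-en-1-yl]-3-methoxyphenyl}methyl 4-methylbenzenesulfonate, present as its sodium alkoxide (formed in the flask, not isolated) | COc1cccc(COS(=O)(=O)c2ccc(C)cc2)c1[C@](O)(C=C)c1ccc2cccc(OC)c2c1OCOCC[Si](C)(C)C | intermediate
13 | (1S)-7-methoxy-1-(8-methoxy-1-{[2-(trimethylsilyl)ethoxy]methoxy}naphthalen-2-yl)-1-vinyl-1,3-dihydro-2-benzofuran | COc1cccc2c1[C@](C=C)(c1ccc3cccc(OC)c3c1OCOCC[Si](C)(C)C)OC2 | intermediate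
14 | 3-lithio derivative of 13, lithium on the OCH2 carbon that becomes C1 (formed in the flask, not isolated) | COc1cccc2c1[C@](C=C)(c1ccc3cccc(OC)c3c1OCOCC[Si](C)(C)C)OC2[Li] | intermediate
15 | (1S)-5-methoxy-4-(8-methoxy-1-{[2-(trimethylsilyl)ethoxy]methoxy}naphthalen-2-yl)-1,2-dihydronaphthalen-1-ol | COc1cccc2c1C(c1ccc3cccc(OC)c3c1OCOCC[Si](C)(C)C)=CC[C@@H]2O | intermediate
16 | (1S,4R)-5-methoxy-4-(8-methoxy-1-{[2-(trimethylsilyl)ethoxy]methoxy}naphthalen-2-yl)-1,2,3,4-tetrahydronaphthalen-1-ol | COc1cccc2c1[C@@H](c1ccc3cccc(OC)c3c1OCOCC[Si](C)(C)C)CC[C@@H]2O | intermediate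
17 | (1S,4R)-4-(1-hydroxy-8-methoxynaphthalen-2-yl)-5-methoxy-1,2,3,4-tetrahydronaphthalen-1-ol | COc1cccc2c1[C@@H](c1ccc3cccc(OC)c3c1O)CC[C@@H]2O | target

Total step count: 9
Longest linear sequence: 8 steps (steps 1, 2, 4, 5, 6, 7, 8 and 9, from naphthalene-1,8-diol)

Steps most likely to fail

Step 7 (proposed new method). The base may metalate an arene position beside a methoxy group, or attack the vinyl group in SN2′ fashion, instead of removing the C1 proton. The lithiated ether may also open to an o-quinodimethane alkoxide before the concerted shift; that species would still cyclise but the stereochemical relay would be lost. The fallback uses only known reactions, sets out from 3 and comes back at 15; ring B is taken from a tetralone and the C4–aryl bond is made by cross-coupling.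
- Compound 3 is ortho-lithiated as in step 4, quenched with B(OiPr)3 and hydrolysed with dilute aqueous NH4Cl to (8-methoxy-1-{[2-(trimethylsilyl)ethoxy]methoxy}naphthalen-2-yl)boronic acid F1.
- Commercial 5-methoxy-3,4-dihydronaphthalen-1(2H)-one (COc1cccc2c1CCCC2=O) is reduced by asymmetric transfer hydrogenation with RuCl(p-cymene)[(S,S)-TsDPEN] in HCO2H/Et3N to (1S)-5-methoxy-1,2,3,4-tetrahydronaphthalen-1-ol F2.
- Silylation (TBSCl, imidazole, DMF) gives tert-butyl{[(1S)-5-methoxy-1,2,3,4-tetrahydronaphthalen-1-yl]oxy}dimethylsilane F3.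
- Benzylic oxidation of the C4 methylene, the position activated by the ortho methoxy group (t-BuOOH, cat. Rh2(caprolactamate)4), should give (4S)-4-[(tert-butyldimethylsilyl)oxy]-8-methoxy-3,4-dihydronaphthalen-1(2H)-one F4.
- Enolisation and triflation (KN(SiMe3)2, PhNTf2, THF, −78 °C) give (4S)-4-[(tert-butyldimethylsilyl)oxy]-8-methoxy-3,4-dihydronaphthalen-1-yl trifluoromethanesulfonate F5.
- Suzuki–Miyaura coupling of F1 with F5 (Pd(OAc)2, SPhos, K3PO4, toluene/H2O) should give tert-butyl{[(1S)-5-methoxy-4-(8-methoxy-1-{[2-(trimethylsilyl)ethoxy]methoxy}naphthalen-2-yl)-1,2-dihydronaphthalen-1-yl]oxy}dimethylsilane F6.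
- Bu4NF in THF at 0 °C removes only the secondary silyl ether and returns 15.

Step 8. The crowded, doubly aryl-substituted alkene may bind iridium too weakly for the hydroxyl to steer the addition, giving poor facial selectivity at C4. The Lewis-acidic cationic catalyst may also dehydrate the homoallylic benzylic alcohol to an arylnaphthalene. The fallback sets out from 15 and comes back at 17; it replaces substrate direction by reagent control on a protected alcohol.
- 15 is silylated (TBSCl, imidazole, DMF) to the silyl ether F6 named above.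
- F6 is hydrogenated with a chiral cationic iridium phosphine–oxazoline catalyst, [Ir(cod)(tBu-PHOX)][B(C6H3(CF3)2)4], using the ligand enantiomer that adds hydrogen to the face of the C1 oxygen. This should give tert-butyl{[(1S,4R)-5-methoxy-4-(8-methoxy-1-{[2-(trimethylsilyl)ethoxy]methoxy}naphthalen-2-yl)-1,2,3,4-tetrahydronaphthalen-1-yl]oxy}dimethylsilane F7.
- Bu4NF in THF/DMPU at 60 °C then removes both silicon-based groups and gives 17 directly.

Step 4. Lithiation of 3 may be incomplete and, above all, the vinyl Grignard addition may stall because the crowded ketone rests as its cyclic hemiketal alkoxide. The fallback sets out from 3 and 7 and comes back at 10; it separates the two additions and uses a slimmer two-carbon nucleophile.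
- The aryllithium from 3 is added to 7 and the mixture is quenched with water to isolate [2-(hydroxymethyl)-6-methoxyphenyl](8-methoxy-1-{[2-(trimethylsilyl)ethoxy]methoxy}naphthalen-2-yl)methanone F8.
- Ethynylmagnesium bromide with CeCl3 in THF should add to the ketone to give rac-1-[2-(hydroxymethyl)-6-methoxyphenyl]-1-(8-methoxy-1-{[2-(trimethylsilyl)ethoxy]methoxy}naphthalen-2-yl)prop-2-yn-1-ol F9.
- Semihydrogenation of the alkyne (H2, Pd/CaCO3 poisoned with Pb(OAc)2, quinoline, EtOAc) gives 10.

Further compounds
F1 | step 7 | (8-methoxy-1-{[2-(trimethylsilyl)ethoxy]methoxy}naphthalen-2-yl)boronic acid | COc1cccc2ccc(B(O)O)c(OCOCC[Si](C)(C)C)c12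
F2 | step 7 | (1S)-5-methoxy-1,2,3,4-tetrahydronaphthalen-1-ol | COc1cccc2c1CCC[C@@H]2O
F3 | step 7 | tert-butyl{[(1S)-5-methoxy-1,2,3,4-tetrahydronaphthalen-1-yl]oxy}dimethylsilane | COc1cccc2c1CCC[C@@H]2O[Si](C)(C)C(C)(C)C
F4 | step 7 | (4S)-4-[(tert-butyldimethylsilyl)oxy]-8-methoxy-3,4-dihydronaphthalen-1(2H)-one | COc1cccc2c1C(=O)CC[C@@H]2O[Si](C)(C)C(C)(C)C
F5 | step 7 | (4S)-4-[(tert-butyldimethylsilyl)oxy]-8-methoxy-3,4-dihydronaphthalen-1-yl trifluoromethanesulfonate | COc1cccc2c1C(OS(=O)(=O)C(F)(F)F)=CC[C@@H]2O[Si](C)(C)C(C)(C)C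
F6 | step 7 | tert-butyl{[(1S)-5-methoxy-4-(8-methoxy-1-{[2-(trimethylsilyl)ethoxy]methoxy}naphthalen-2-yl)-1,2-dihydronaphthalen-1-yl]oxy}dimethylsilane | COc1cccc2c1C(c1ccc3cccc(OC)c3c1OCOCC[Si](C)(C)C)=CC[C@@H]2O[Si](C)(C)C(C)(C)C
F7 | step 8 | tert-butyl{[(1S,4R)-5-methoxy-4-(8-methoxy-1-{[2-(trimethylsilyl)ethoxy]methoxy}naphthalen-2-yl)-1,2,3,4-tetrahydronaphthalen-1-yl]oxy}dimethylsilane | COc1cccc2c1[C@@H](c1ccc3cccc(OC)c3c1OCOCC[Si](C)(C)C)CC[C@@H]2O[Si](C)(C)C(C)(C)C
F8 | step 4 | [2-(hydroxymethyl)-6-methoxyphenyl](8-methoxy-1-{[2-(trimethylsilyl)ethoxy]methoxy}naphthalen-2-yl)methanone | COc1cccc(CO)c1C(=O)c1ccc2cccc(OC)c2c1OCOCC[Si](C)(C)C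
F9 | step 4 | rac-1-[2-(hydroxymethyl)-6-methoxyphenyl]-1-(8-methoxy-1-{[2-(trimethylsilyl)ethoxy]methoxy}naphthalen-2-yl)prop-2-yn-1-ol | COc1cccc(CO)c1C(O)(C#C)c1ccc2cccc(OC)c2c1OCOCC[Si](C)(C)C
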